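**Retrosynthetic overview**

1. The strategy rests on ring B of the ketone-bearing half: a 1-naphthol whose hydroxyl sits on C9, next to the ring A carbon C8a. This is the oxygen pattern left when the oxygen bridge of an aryne–furan adduct is opened, so C8a–C9 and C4b–C4a are cut to give a ring A 3-bromoaryne and a furan whose oxygen becomes the C9 hydroxyl.
2. The furan partner 27 already carries ring C (C1 gem-dimethyl, C2 ketone, C3 methyl ketal, C4–O) and the cis-fused dioxane to the right half. It is built by opening an epoxide at C4 with the 3'-oxygen of the right-half catechol, oxidation to the 2,3-dione, hemiketal closure by the 2'-oxygen and exchange with methanol.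
3. The furan-fused ring C comes from 3-bromofuran-2-carbaldehyde by aldol condensation, intramolecular Pd α-arylation (quaternary C1), desaturation and Jacobsen epoxidation. The epoxidation fixes C4, and C3 follows from it.
4. The right-half phenanthrene comes from a Suzuki–Miyaura biaryl coupling (rings A' and C') and a Friedel–Crafts acylation that closes ring B' at C9'–C8a'.
5. Order of ring formation: ring C on the furan, then ring B', then the dioxane, then rings A/B by the aryne step; the C5 bromine and the 6'-pivalate are removed last.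

Key step: step 22

Assumption: both halves carry phenanthrene locants (primes for the fully aromatic half); furan-series intermediates also carry benzofuran locants, where benzofuran C4, C5, C6, C7 are C1, C2, C3, C4 of the target.

**Furan-fused ring C**

Step 1
Reactants: 1 3-bromofuran-2-carbaldehyde; 2 3-methylbutan-2-one
Product: 3 (E)-1-(3-bromofuran-2-yl)-4-methylpent-1-en-3-one
Conditions: NaOH (aq), EtOH, 0 °C → rt
Reagents that add atoms: none
Why: Claisen–Schmidt condensation; the ketone reacts through its methyl group because only that aldol can dehydrate, giving the conjugated (E)-enone.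

Step 2
Reactants: 3 (E)-1-(3-bromofuran-2-yl)-4-methylpent-1-en-3-one
Product: 4 1-(3-bromofuran-2-yl)-4-methylpentan-3-one
Conditions: H2 (1 atm), RhCl(PPh3)3 (cat.), benzene/EtOH, rt
Reagents that add atoms: none
Why: Homogeneous hydrogenation saturates the conjugated disubstituted C=C and should leave the C–Br bond, the furan and the ketone untouched.

Step 3
Reactants: 4 1-(3-bromofuran-2-yl)-4-methylpentan-3-one
Product: 5 4,4-dimethyl-6,7-dihydro-1-benzofuran-5(4H)-one
Conditions: Pd2(dba)3 (cat.), P(t-Bu)3·HBF4, NaOt-Bu, toluene, 70 °C, high dilution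
Reagents that add atoms: none
Why: Intramolecular Pd-catalysed ketone α-arylation; the two enolates equilibrate and only the methine enolate can close a six-membered ring, which creates the quaternary C1 of the target.

Step 4
Reactants: 5 4,4-dimethyl-6,7-dihydro-1-benzofuran-5(4H)-one
Product: 7 4,4-dimethyl-1-benzofuran-5(4H)-one, via silyl enol ether 6 (not isolated)
Conditions: LiN(i-Pr)2, Me3SiCl, THF, −78 °C; then Pd(OAc)2, MeCN, rt
Reagents that add atoms: none
Why: Saegusa–Ito desaturation; C6 is the only enolisable position, and β-hydride loss from the furylic C7 gives the cis enone.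

Step 5
Reactants: 7 4,4-dimethyl-1-benzofuran-5(4H)-one
Product: 8 (6R,7S)-6,7-epoxy-4,4-dimethyl-6,7-dihydro-1-benzofuran-5(4H)-one
Conditions: (R,R)-N,N'-bis(3,5-di-tert-butylsalicylidene)-1,2-cyclohexanediaminomanganese chloride (cat.), m-CPBA, N-methylmorpholine N-oxide, CH2Cl2, −78 °C
Reagents that add atoms: m-chloroperbenzoic acid, O=C(OO)c1cccc(Cl)c1
Why: Jacobsen epoxidation of a cis-disubstituted, heteroaryl-conjugated alkene; by analogy with cis-cinnamate esters the (R,R)-catalyst should give the (6R,7S)-epoxide (the antipodal catalyst is the remedy if the sense is opposite), and the peracid alone should not attack the electron-poor enone at −78 °C, so no racemic background is expected.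

Step 6
Reactants: 8 (6R,7S)-6,7-epoxy-4,4-dimethyl-6,7-dihydro-1-benzofuran-5(4H)-one
Product: 9 (5S,6S,7S)-6,7-epoxy-4,4-dimethyl-4,5,6,7-tetrahydro-1-benzofuran-5-ol (hydroxyl cis to the epoxide)
Conditions: NaBH4, CeCl3·7H2O, MeOH, −40 °C; used crude
Reagents that add atoms: none
Why: Luche reduction; hydride should add anti to the epoxide oxygen to give the cis epoxy alcohol (the new C5 centre is re-oxidised in step 17), which removes the carbonyl that would invite attack at C6 or β-elimination of aryloxide in step 16 and cannot undergo Payne migration.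

**Right-half catechol**

Step 7
Reactants: 10 3-methylcatechol
Product: 11 4-methyl-1,3-benzodioxole
Conditions: CH2Br2, Cs2CO3, DMF, 110 °C
Reagents that add atoms: dibromomethane, BrCBr
Why: Double Williamson etherification ties both phenols into a methylene acetal that survives bases, Pd catalysis and strong acid.

Step 8
Reactants: 11 4-methyl-1,3-benzodioxole
Product: 12 5-bromo-4-methyl-1,3-benzodioxole
Conditions: NBS, MeCN, 0 °C → rt
Reagents that add atoms: N-bromosuccinimide, O=C1CCC(=O)N1Br
Why: Electrophilic aromatic bromination goes para to a ring oxygen, and of the two such positions the one ortho to the methyl group (the future C10a') is the more activated.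

Step 9
Reactants: 12 5-bromo-4-methyl-1,3-benzodioxole; 13 tert-butyl acetate
Product: 14 tert-butyl 2-(4-methyl-1,3-benzodioxol-5-yl)acetate
Conditions: LiN(SiMe3)2, Pd(dba)2 (cat.), P(t-Bu)3, toluene, rt
Reagents that add atoms: none
Why: Pd-catalysed α-arylation of an ester enolate installs the two-carbon unit that becomes C10' and C9'.

Step 10
Reactants: 14 tert-butyl 2-(4-methyl-1,3-benzodioxol-5-yl)acetate
Product: 15 tert-butyl 2-(6-bromo-4-methyl-1,3-benzodioxol-5-yl)acetate
Conditions: NBS, MeCN, rt
Reagents that add atoms: N-bromosuccinimide, O=C1CCC(=O)N1Br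
Why: The second electrophilic bromination takes the only remaining position para to a ring oxygen (the future C4a'), since positions ortho to the oxygens of a benzodioxole are far less reactive.

Step 11
Reactants: 16 5-bromo-2-methylphenol
Product: 17 5-bromo-2-methylphenyl pivalate
Conditions: t-BuCOCl, Et3N, DMAP (cat.), CH2Cl2, 0 °C → rt
Reagents that add atoms: pivaloyl chloride, CC(C)(C)C(Cl)=O
Why: O-Acylation masks the future 6'-hydroxyl as a hindered ester that tolerates acid, fluoride and Pd, and leaves by methanolysis at the end.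

Step 12
Reactants: 17 5-bromo-2-methylphenyl pivalate; 15 tert-butyl 2-(6-bromo-4-methyl-1,3-benzodioxol-5-yl)acetate
Product: 19 tert-butyl 2-{4-methyl-6-[4-methyl-3-(pivaloyloxy)phenyl]-1,3-benzodioxol-5-yl}acetate, via aryl pinacol boronate 18 (not isolated)
Conditions: B2pin2, Pd(dppf)Cl2 (cat.), KOAc, 1,4-dioxane, 90 °C; then 15, K3PO4, H2O (small amount), 90 °C
Reagents that add atoms: none
Why: Miyaura borylation of 17 followed in the same flask by Suzuki–Miyaura coupling with 15 forms the C4a'–C4b' biaryl bond.

Step 13
Reactants: 19 tert-butyl 2-{4-methyl-6-[4-methyl-3-(pivaloyloxy)phenyl]-1,3-benzodioxol-5-yl}acetate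
Product: 21 9-hydroxy-1,7-dimethyl-2,3-methylenedioxyphenanthren-6-yl pivalate, via free arylacetic acid 20 (not isolated)
Conditions: P2O5/MeSO3H, CH2Cl2, 0 °C → rt
Reagents that add atoms: none
Why: The acid cleaves the tert-butyl ester and the acylium ion closes ring B' by intramolecular Friedel–Crafts acylation para to the pivaloyloxy group, which places the oxygen on C9' next to ring A'.

Step 14
Reactants: 21 9-hydroxy-1,7-dimethyl-2,3-methylenedioxyphenanthren-6-yl pivalate
Product: 22 9-methoxy-1,7-dimethyl-2,3-methylenedioxyphenanthren-6-yl pivalate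
Conditions: MeI, K2CO3, acetone, rt, under N2
Reagents that add atoms: iodomethane, CI
Why: Williamson O-methylation of the acidic phenanthren-9-ol, run without air because this phenol oxidises easily.

Step 15
Reactants: 22 9-methoxy-1,7-dimethyl-2,3-methylenedioxyphenanthren-6-yl pivalate
Product: 23 2,3-dihydroxy-9-methoxy-1,7-dimethylphenanthren-6-yl pivalate
Conditions: BCl3, CH2Cl2, −78 → 0 °C; then aq. HCl, THF, rt
Reagents that add atoms: none
Why: Lewis-acid cleavage of the methylene acetal, for which BCl3 is selective over an aryl methyl ether and an aryl ester.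

**Union and ketal**

Step 16
Reactants: 9 (5S,6S,7S)-epoxy alcohol; 23 right-half catechol
Product: 24 (5S,6S,7R)-7-{[2-hydroxy-9-methoxy-1,7-dimethyl-6-(pivaloyloxy)phenanthren-3-yl]oxy}-4,4-dimethyl-4,5,6,7-tetrahydro-1-benzofuran-5,6-diol
Conditions: Cs2CO3 (0.3 equiv), degassed DMF, 50 °C, argon
Reagents that add atoms: none
Why: Base-mediated SN2 opening of a hetero-benzylic epoxide by a phenoxide; the less hindered 3'-oxygen (the 2'-oxygen is flanked by the C1' methyl) attacks the furylic C7 anti to the C–O bond, so C7 is inverted to the configuration needed at C4 of the target.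

Step 17
Reactants: 24 diol ether
Product: 26 (6S,7S)-cis-fused hemiketal (6-hydroxy analogue of 27), via open 5,6-dione 25 (not isolated)
Conditions: (COCl)2, DMSO, CH2Cl2, −78 °C; then Et3N, −78 → 0 °C
Reagents that add atoms: none
Why: Swern oxidation of both secondary alcohols gives the 5,6-dione, whose more electrophilic C6 carbonyl (C3 of the target) is captured at once by the neighbouring 2'-phenol; the new C6 centre is set by C7 through the cis ring fusion, and fast closure should keep the C7 proton from enolising.

Step 18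
Reactants: 26 hemiketal
Product: 27 (6S,7S)-methyl ketal: 4,4-dimethyl-6,7-dihydro-1-benzofuran-5(4H)-one whose C7 carries the 3'-oxygen and whose C6 carries methoxyl and the 2'-oxygen of the 9'-methoxy-1',7'-dimethyl-6'-(pivaloyloxy)phenanthrene, with 6-OMe cis to 7-H
Conditions: MeOH, camphorsulfonic acid (cat.), 3 Å molecular sieves, 40 °C
Reagents that add atoms: methanol, CO
Why: Acid-catalysed exchange of the hemiketal hydroxyl for methoxyl through the oxocarbenium ion (Fischer-type ketalisation) under equilibrating conditions; the cis-fused ketal with axial methoxyl (anomeric effect) is expected as the thermodynamic product and has the C3 configuration of the target.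

**Aryne precursor**

Step 19
Reactants: 28 3-methoxy-4-methylphenol
Product: 29 2-iodo-5-methoxy-4-methylphenol
Conditions: N-iodosuccinimide, TsOH (cat.), MeCN, 0 °C
Reagents that add atoms: N-iodosuccinimide, O=C1CCC(=O)N1I
Why: Electrophilic iodination takes the less hindered activated position, ortho to the hydroxyl and para to the methoxyl, not the site between the two oxygens.

Step 20
Reactants: 29 2-iodo-5-methoxy-4-methylphenol
Product: 30 2-bromo-6-iodo-3-methoxy-4-methylphenol
Conditions: NBS, CH2Cl2, 0 °C
Reagents that add atoms: N-bromosuccinimide, O=C1CCC(=O)N1Br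
Why: Electrophilic bromination takes the last activated position, between the hydroxyl and the methoxyl, which places the future C5 bromine.

Step 21
Reactants: 30 2-bromo-6-iodo-3-methoxy-4-methylphenol
Product: 33 2-bromo-3-methoxy-4-methyl-6-(trimethylsilyl)phenyl triflate, via aryl trimethylsilyl ether 31 (not isolated), via lithium 2-silylphenoxide 32 (not isolated)
Conditions: (Me3Si)2NH, THF, 65 °C, then evaporation; n-BuLi, THF, −100 °C; Tf2O, −100 → −78 °C
Reagents that add atoms: hexamethyldisilazane, C[Si](C)(C)N[Si](C)(C)C; triflic anhydride, O=S(=O)(OS(=O)(=O)C(F)(F)F)C(F)(F)F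
Why: O-Silylation, then iodine–lithium exchange (much faster than exchange of the bromine) triggers the retro-Brook 1,3-shift of silicon from oxygen to carbon, and the phenoxide is trapped as the triflate.

**Key step and end game**

Step 22
Reactants: 27 furan methyl ketal; 33 2-bromo-3-methoxy-4-methyl-6-(trimethylsilyl)phenyl triflate
Product: 36 5-bromo-6'-O-pivaloyl actephilol C, via 3-bromoaryne 34 (not isolated), via 9,4a-epoxide cycloadduct 35 (not isolated)
Conditions: CsF, MeCN, rt (33 added slowly); then MeSO3H, MeOH, rt, same flask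
Reagents that add atoms: none
Why: Fluoride removes the silyl group of 33 and expels triflate to give aryne 34, which adds across furan carbons C9 and C4a of 27 in a concerted, asynchronous [4+2] cycloaddition (aryne–furan Diels–Alder), forming C8a–C9 and C4b–C4a and closing ring B as a six-membered carbocycle by annulation, with 7-oxabenzonorbornadiene 35 formed as both facial adducts. Acid then protonates the bridging oxygen, the C4a–O bond breaks to the tertiary, benzylic and allylic cation, and loss of the C9 proton aromatises ring B with the oxygen left as the C9 naphthol, the standard isomerisation of 1,4-epoxy-1,4-dihydronaphthalenes to 1-naphthols. No stereocentre is created: the bridgehead centres of 35 vanish on aromatisation, so both facial adducts converge, while C3 and C4 are untouched and the methyl ketal re-forms in methanol if it ionises. The selectivity needed is regiochemical: the inductively withdrawing bromine distorts the aryne so that the distal carbon C8a is the electrophilic terminus, which pairs with the more nucleophilic, unsubstituted furan α-carbon C9 in the leading bond, and the substituted C4a closes the longer, later bond beside the bromine. Chemoselectivity rests on 27 having no enolisable ketone and no free hydroxyl, and on the furan being far more reactive towards arynes than the methoxyphenanthrene or the ester.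

Step 23
Reactants: 36 5-bromo-6'-O-pivaloyl actephilol C
Product: 37 6'-O-pivaloyl actephilol C
Conditions: Pd(OAc)2 (cat.), PPh3, HCO2H, Et3N, DMF, 80 °C
Reagents that add atoms: none
Why: Pd-catalysed transfer hydrogenolysis of the aryl bromide with formate as hydride donor removes the C5 control element; the free naphthol, ketone, ketal and ester are tolerated.

Step 24
Reactants: 37 6'-O-pivaloyl actephilol C
Product: 38 actephilol C
Conditions: K2CO3, MeOH, rt
Reagents that add atoms: none
Why: Base-mediated methanolysis of the aryl pivalate frees the 6'-phenol; the C2 ketone has no α-hydrogen and the ketal is stable to base, so C3 and C4 are not at risk.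

**Compound list**

1 | 3-bromofuran-2-carbaldehyde | O=Cc1occc1Br | starting material
2 | 3-methylbutan-2-one | CC(=O)C(C)C | starting material
3 | (E)-1-(3-bromofuran-2-yl)-4-methylpent-1-en-3-one | CC(C)C(=O)/C=C/c1occc1Br | intermediate
4 | 1-(3-bromofuran-2-yl)-4-methylpentan-3-one | CC(C)C(=O)CCc1occc1Br | intermediate
5 | 4,4-dimethyl-6,7-dihydro-1-benzofuran-5(4H)-one | CC1(C)C(=O)CCc2occc12 | intermediate
6 | 4,4-dimethyl-5-(trimethylsilyloxy)-4,7-dihydro-1-benzofuran (silyl enol ether, not isolated) | CC1(C)C(O[Si](C)(C)C)=CCc2occc12 | intermediate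
7 | 4,4-dimethyl-1-benzofuran-5(4H)-one | CC1(C)C(=O)C=Cc2occc12 | intermediate
8 | (6R,7S)-6,7-epoxy-4,4-dimethyl-6,7-dihydro-1-benzofuran-5(4H)-one | O=C1[C@@H]2O[C@@H]2c2occc2C1(C)C | intermediate
9 | (5S,6S,7S)-6,7-epoxy-4,4-dimethyl-4,5,6,7-tetrahydro-1-benzofuran-5-ol | O[C@@H]1[C@@H]2O[C@@H]2c2occc2C1(C)C | intermediate
10 | 3-methylcatechol | Cc1cccc(O)c1O | starting material
11 | 4-methyl-1,3-benzodioxole | Cc1cccc2c1OCO2 | intermediate
12 | 5-bromo-4-methyl-1,3-benzodioxole | Cc1c(Br)ccc2c1OCO2 | intermediate
13 | tert-butyl acetate | CC(=O)OC(C)(C)C | starting material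
14 | tert-butyl 2-(4-methyl-1,3-benzodioxol-5-yl)acetate | Cc1c(CC(=O)OC(C)(C)C)ccc2c1OCO2 | intermediate
15 | tert-butyl 2-(6-bromo-4-methyl-1,3-benzodioxol-5-yl)acetate | Cc1c(CC(=O)OC(C)(C)C)c(Br)cc2c1OCO2 | intermediate
16 | 5-bromo-2-methylphenol | Cc1ccc(Br)cc1O | starting material
17 | 5-bromo-2-methylphenyl pivalate | Cc1ccc(Br)cc1OC(=O)C(C)(C)C | intermediate
18 | 2-methyl-5-(4,4,5,5-tetramethyl-1,3,2-dioxaborolan-2-yl)phenyl pivalate (not isolated) | Cc1ccc(B2OC(C)(C)C(C)(C)O2)cc1OC(=O)C(C)(C)C | intermediate
19 | tert-butyl 2-{4-methyl-6-[4-methyl-3-(pivaloyloxy)phenyl]-1,3-benzodioxol-5-yl}acetate | Cc1c(CC(=O)OC(C)(C)C)c(-c3ccc(C)c(OC(=O)C(C)(C)C)c3)cc2c1OCO2 | intermediate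
20 | 2-{4-methyl-6-[4-methyl-3-(pivaloyloxy)phenyl]-1,3-benzodioxol-5-yl}acetic acid (not isolated) | Cc1c(CC(=O)O)c(-c3ccc(C)c(OC(=O)C(C)(C)C)c3)cc2c1OCO2 | intermediate
21 | 9-hydroxy-1,7-dimethyl-2,3-methylenedioxyphenanthren-6-yl pivalate | Cc1c2OCOc2cc2c1cc(O)c1cc(C)c(OC(=O)C(C)(C)C)cc12 | intermediate
22 | 9-methoxy-1,7-dimethyl-2,3-methylenedioxyphenanthren-6-yl pivalate | Cc1c2OCOc2cc2c1cc(OC)c1cc(C)c(OC(=O)C(C)(C)C)cc12 | intermediate
23 | 2,3-dihydroxy-9-methoxy-1,7-dimethylphenanthren-6-yl pivalate | Cc1c(O)c(O)cc2c1cc(OC)c1cc(C)c(OC(=O)C(C)(C)C)cc12 | intermediate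
24 | (5S,6S,7R)-7-{[2-hydroxy-9-methoxy-1,7-dimethyl-6-(pivaloyloxy)phenanthren-3-yl]oxy}-4,4-dimethyl-4,5,6,7-tetrahydro-1-benzofuran-5,6-diol | O[C@@H]1[C@H](O)[C@@H](Oc2cc3c(cc(OC)c4cc(C)c(OC(=O)C(C)(C)C)cc43)c(C)c2O)c2occc2C1(C)C | intermediate
25 | (7S)-7-aryloxy-4,4-dimethyl-1-benzofuran-5,6(4H,7H)-dione, aryl as in 24 (not isolated) | O=C1C(=O)[C@@H](Oc2cc3c(cc(OC)c4cc(C)c(OC(=O)C(C)(C)C)cc43)c(C)c2O)c2occc2C1(C)C | intermediate
26 | (6S,7S)-cis-fused hemiketal (6-hydroxy analogue of 27) | c12occc1C(C)(C)C(=O)[C@@]1(O)Oc3c(cc4c(cc(OC)c5cc(C)c(OC(=O)C(C)(C)C)cc54)c3C)O[C@@H]21 | intermediate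
27 | (6S,7S)-cis-fused methyl ketal, furan partner of the key step | c12occc1C(C)(C)C(=O)[C@@]1(OC)Oc3c(cc4c(cc(OC)c5cc(C)c(OC(=O)C(C)(C)C)cc54)c3C)O[C@@H]21 | intermediate
28 | 3-methoxy-4-methylphenol | COc1cc(O)ccc1C | starting material
29 | 2-iodo-5-methoxy-4-methylphenol | COc1cc(O)c(I)cc1C | intermediate
30 | 2-bromo-6-iodo-3-methoxy-4-methylphenol | COc1c(Br)c(O)c(I)cc1C | intermediate
31 | (2-bromo-6-iodo-3-methoxy-4-methylphenoxy)trimethylsilane (not isolated) | COc1c(Br)c(O[Si](C)(C)C)c(I)cc1C | intermediate
32 | lithium 2-bromo-3-methoxy-4-methyl-6-(trimethylsilyl)phenoxide (not isolated) | COc1c(Br)c([O-])c([Si](C)(C)C)cc1C.[Li+] | intermediate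
33 | 2-bromo-3-methoxy-4-methyl-6-(trimethylsilyl)phenyl triflate | COc1c(Br)c(OS(=O)(=O)C(F)(F)F)c([Si](C)(C)C)cc1C | intermediate
34 | 3-bromo-4-methoxy-5-methylbenzyne (not isolated) | COC1=C(Br)C#CC=C1C | intermediate
35 | 9,4a-epoxy-4a,9-dihydro cycloadduct of 27 and 34, both facial isomers (not isolated) | COc1c(Br)c2c(cc1C)C3C=C4C(C)(C)C(=O)[C@@]5(OC)Oc6c(C)c7cc(OC)c8cc(C)c(OC(=O)C(C)(C)C)cc8c7cc6O[C@H]5C42O3 | intermediate
36 | 5-bromo-6'-O-pivaloyl actephilol C | COc1c(Br)c2c3c(cc(O)c2cc1C)C(C)(C)C(=O)[C@@]1(OC)Oc2c(cc4c(cc(OC)c5cc(C)c(OC(=O)C(C)(C)C)cc54)c2C)O[C@@H]31 | intermediate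
37 | 6'-O-pivaloyl actephilol C | COc1cc2c3c(cc(O)c2cc1C)C(C)(C)C(=O)[C@@]1(OC)Oc2c(cc4c(cc(OC)c5cc(C)c(OC(=O)C(C)(C)C)cc54)c2C)O[C@@H]31 | intermediate
38 | actephilol C, (3S,4S) | COc1cc2c3c(cc(O)c2cc1C)C(C)(C)C(=O)[C@@]1(OC)Oc2c(cc4c(cc(OC)c5cc(C)c(O)cc54)c2C)O[C@@H]31 | target

**Step count**

Total: 24 steps. Longest linear sequence: 14 steps (from 3-methylcatechol 10 through steps 7–10, 12–18 and 22–24).

**Steps most likely to fail**

1. Step 22. The regiochemical bias may erode: the bond between C4a and C4b forces the bulky C4 substituent against the bromine, so the sterically easier, wrongly oriented adduct (methoxyl and methyl exchanged on ring A) may compete with the electronically preferred one. Fallback, setting out from 27: the control element is moved to C8 and changed to silicon. A 3-silylaryne is attacked by the nucleophilic furan terminus at the carbon next to silicon and also keeps the bulky furan terminus away from silicon, so steric and electronic bias point the same way. Commercial 4-methoxy-3-methylphenol would be dibrominated with NBS to 2,6-dibromo-4-methoxy-3-methylphenol F1. Two rounds of O-silylation and n-BuLi-induced retro-Brook migration would give 4-methoxy-3-methyl-2,6-bis(trimethylsilyl)phenol F2, and Tf2O would give its triflate F3. CsF should remove the silyl group flanked by hydrogen; the aryne adds to 27 and acid opening as in step 22 should give 8-(trimethylsilyl)-6'-O-pivaloyl actephilol C F4. Protodesilylation with Bu4NF in wet THF returns to 37, and step 23 falls away.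

2. Step 5. Oxygen transfer to an electron-poor cis-enone may be slow and poorly enantioselective, and the oxidant may attack the furan. Fallback, setting out from 7: Corey–Bakshi–Shibata reduction with (S)-2-methyl-CBS-oxazaborolidine and BH3·SMe2 (taking the quaternary carbon as the large flank) would give (5R)-4,4-dimethyl-4,5-dihydro-1-benzofuran-5-ol F5. Hydroxyl-directed epoxidation with VO(acac)2 and t-BuOOH then delivers oxygen syn to the hydroxyl and gives epoxy alcohol 9 directly, so steps 5 and 6 fall away.

3. Step 17. The double oxidation may cleave the vicinal diol or touch the free phenol, and the open dione may enolise at C7 under Et3N before the hemiketal closes, which would erode the enantiomeric purity. Fallback, setting out from 8: the reduction of step 6 is omitted and catechol 23 is added to the epoxy ketone itself (Cs2CO3 cat., MeCN, 0 °C, short reaction time) to give the α-hydroxy ketone F6, the (6R,7R)-6-hydroxy-7-aryloxy ketone. A single, base-free oxidation with Dess–Martin periodinane and NaHCO3 (or Cu(OAc)2 in AcOH) then leads to hemiketal 26.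

**Further compounds**

F1 | step 22 | 2,6-dibromo-4-methoxy-3-methylphenol | COc1cc(Br)c(O)c(Br)c1C
F2 | step 22 | 4-methoxy-3-methyl-2,6-bis(trimethylsilyl)phenol | COc1cc([Si](C)(C)C)c(O)c([Si](C)(C)C)c1C
F3 | step 22 | 4-methoxy-3-methyl-2,6-bis(trimethylsilyl)phenyl triflate | COc1cc([Si](C)(C)C)c(OS(=O)(=O)C(F)(F)F)c([Si](C)(C)C)c1C
F4 | step 22 | 8-(trimethylsilyl)-6'-O-pivaloyl actephilol C | COc1cc2c3c(cc(O)c2c([Si](C)(C)C)c1C)C(C)(C)C(=O)[C@@]1(OC)Oc2c(cc4c(cc(OC)c5cc(C)c(OC(=O)C(C)(C)C)cc54)c2C)O[C@@H]31
F5 | step 5 | (5R)-4,4-dimethyl-4,5-dihydro-1-benzofuran-5-ol | O[C@@H]1C=Cc2occc2C1(C)C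
F6 | step 17 | (6R,7R)-6-hydroxy-7-{[2-hydroxy-9-methoxy-1,7-dimethyl-6-(pivaloyloxy)phenanthren-3-yl]oxy}-4,4-dimethyl-6,7-dihydro-1-benzofuran-5(4H)-one | O=C1[C@H](O)[C@@H](Oc2cc3c(cc(OC)c4cc(C)c(OC(=O)C(C)(C)C)cc43)c(C)c2O)c2occc2C1(C)C
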